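All constants were chosen freely; what happens was integrated by code.

Slowness came first: I looked for the step that would hold this flask back.

substrate 1.6 M; gas 200 mM (held); time 1.0 h

    substrate + reagent → product, rate k1*[substrate]^1.5*[reagent]^0.5 (k1 = 1.9 /M/h)
    gas ⇌ reagent, rate k2*(csat - [reagent]) (k2 = 120 /h, csat = 200 mM)

1. amount of product at 1.0 h, in percent of the substrate charged
2. the change that raises the amount of product at 1.0 h, in percent of the substrate charged most ("none" if none brings more than 2 percentage points) (amber / blue / none)
3. amount of product at 1.0 h, in percent of the substrate charged, after blue

- amber: doubling the transfer coefficient of step 2, all else as stated
- blue: doubling the saturation concentration of gas, all else as stated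

I solved the run at both ends. At the start, the empty solution fills with reagent in about 0.500 min, far less than the run time of 1.0 h. After that, step 2 can carry up to 24.0 M/h, much faster than the 1.72 M/h that step 1 asks at the start. Step 1 is therefore the rate-limiting step, and once the solution has filled, I put reagent about 14.3 mM below saturation at that starting demand. Joining the ends, I held [reagent] at 200 mM, so [substrate] falls as its charge divided by the square of one plus t over a clock. This substrate clock, the time in which [substrate] falls to a quarter of its charge with reagent held at saturation, is two divided by k1 and by the root of charge times saturation: 1.86 h. It gave 57.7 %, which I took as slightly high, given the gap in reagent.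

Amber leaves the clock unchanged, since k2 is not in it, and halves the gap. Taking the gap at the starting demand and the yield as proportional to the rate, I put the gain at about 1 percentage point, below the 2 points that counts. Blue shortens the clock to 1.32 h, which gave 67.7 %, a gain of 10 points. I chose blue.

The forecast gave 56.9 %, blue and 67.3 %, on the ground that “dissolved reagent stays close to saturation”. Its two yields stood below mine.

The simulation gave 57.0 %. Amber added 0.37 points and blue 10 points, so the answer was blue, at 67.3 %. In the flask, reagent read 0.188 M at 0.100 h and 0.196 M at 1.00 h, and the yield lay 0.70 points under the clock's figure. The same flask read at 4.0 h is 2.15 clocks along, for which the clock of 1.86 h gives 89.9 %. That neighbour held 89.8 % product, with reagent at 0.200 M and 10 % of the substrate left.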